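The route rests on cutting ring C (the dihydropyran O1–C2–C3–C4 fused to ring A at C4a and C8a) back to a salicylaldehyde, styrene and trimethyl orthoformate. The key step exploits that the O1–C2 and C3–C4 bonds bracket a styrene-derived C2–C3 unit next to C8a, the only carbon of ring A bearing a free hydroxyl: an acid-generated methoxy ortho-quinone methide adds styrene in an oxa-[4+2] reaction under a confined chiral Brønsted acid, closing ring C and setting C2 (R) at once. Its precursor is 4,6-bis(benzyloxy)-2-hydroxy-5-methylbenzaldehyde already carrying at C3 the (S)-configured isobutyl/syncarpic side chain as its enol methyl ether.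

Key step: step 11

Remark: the triketone ring is symmetric, so its enol methyl ether has a single constitution; C4 of the 4-methoxyflavan is carried as an epimer pair; for each chiral catalyst the enantiomer that delivers the stated configuration is to be fixed in a test reaction.

Step 1
Reactants: 1 3,5-dihydroxy-4-methylbenzoic acid
Product: 3 3,5-bis(benzyloxy)-4-methylbenzoic acid, via benzyl ester 2 (not isolated)
Conditions: BnBr (3.3 equiv), K2CO3 (4 equiv), DMF, 60 °C; then NaOH (aq), MeOH/THF, 65 °C; HCl to pH 2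
Reagents that add atoms: benzyl bromide, BrCc1ccccc1
Why: Williamson alkylation should benzylate both phenols and the carboxylate, and saponification of the benzyl ester returns the acid with the two aryl benzyl ethers in place.

Step 2
Reactants: 3 3,5-bis(benzyloxy)-4-methylbenzoic acid
Product: 4 1-[3,5-bis(benzyloxy)-4-methylphenyl]ethan-1-one
Conditions: MeLi (2.3 equiv), THF, 0 °C to rt; poured into 1 M HCl at 0 °C
Reagents that add atoms: methyllithium, [Li]C
Why: Addition of methyllithium to the lithium carboxylate should give a geminal dialkoxide that is stable until the quench and then collapses to the methyl ketone.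

Step 3
Reactants: 4 1-[3,5-bis(benzyloxy)-4-methylphenyl]ethan-1-one
Product: 6 3,5-bis(benzyloxy)-4-methylphenol, via aryl acetate 5 (not isolated)
Conditions: mCPBA (1.5 equiv), CF3CO2H (0.2 equiv), CH2Cl2, 0 °C to rt; aq. Na2S2O3/NaHCO3 wash; then K2CO3 (0.3 equiv), MeOH, rt
Reagents that add atoms: 3-chloroperoxybenzoic acid, OOC(=O)c1cccc(Cl)c1
Why: Baeyer–Villiger oxidation, in which aryl migrates in preference to methyl, should turn the acetyl group into an acetoxy group, and methanolysis of the aryl acetate frees the phenol oxygen that later becomes O1.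

Step 4
Reactants: 6 3,5-bis(benzyloxy)-4-methylphenol; 7 paraformaldehyde
Product: 8 4,6-bis(benzyloxy)-2-hydroxy-5-methylbenzaldehyde
Conditions: MgCl2 (anhydrous, 1.5 equiv), Et3N (3.75 equiv), 7 (6.75 equiv), MeCN, reflux; 1 M HCl work-up
Reagents that add atoms: none
Why: Magnesium-mediated ortho-formylation: the magnesium phenoxide directs formaldehyde to the ortho carbon and a second formaldehyde oxidises the benzylic alkoxide, the two ortho positions being equivalent and the para position blocked by methyl.

Step 5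
Reactants: 8 4,6-bis(benzyloxy)-2-hydroxy-5-methylbenzaldehyde; 9 ethyl (triphenylphosphoranylidene)acetate
Product: 10 5,7-bis(benzyloxy)-6-methyl-2H-chromen-2-one
Conditions: 9 (1.3 equiv), N,N-diethylaniline, 210 °C
Reagents that add atoms: none
Why: Wittig olefination with the stabilised ylide followed by thermal E to Z isomerisation and lactonisation onto the ortho hydroxyl (loss of ethanol) should give the coumarin.

Step 6
Reactants: 10 5,7-bis(benzyloxy)-6-methyl-2H-chromen-2-one; 11 isobutylmagnesium bromide
Product: 12 (4R)-5,7-bis(benzyloxy)-6-methyl-4-(2-methylpropyl)-3,4-dihydro-2H-chromen-2-one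
Conditions: CuBr·SMe2 (5 mol%), 1-[2-(dicyclohexylphosphino)ferrocenyl]ethyldiphenylphosphine (Josiphos family, enantiomer giving 4R, 6 mol%), 11 (1.5 equiv), tBuOMe, −75 °C; aq. NH4Cl at −75 °C
Reagents that add atoms: none
Why: Copper-catalysed asymmetric conjugate addition of a Grignard reagent to a coumarin, in which the chiral diphosphine–copper complex delivers the isobutyl group to one face of C4 (catalyst control) and the magnesium enolate is protonated cold so that the lactone survives.

Step 7
Reactants: 13 methyl isobutyrate; 14 isobutyryl chloride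
Product: 15 methyl 2,2,4-trimethyl-3-oxopentanoate
Conditions: LDA (1.05 equiv), THF, −78 °C; enolate added to 14 (1.0 equiv), −78 °C to rt
Reagents that add atoms: none
Why: Claisen-type C-acylation of the lithium ester enolate by the acid chloride should give the β-keto ester, which has no hydrogen between its carbonyl groups and is protected from double acylation by the inverse addition.

Step 8
Reactants: 12 (4R)-5,7-bis(benzyloxy)-6-methyl-4-(2-methylpropyl)-3,4-dihydro-2H-chromen-2-one; 15 methyl 2,2,4-trimethyl-3-oxopentanoate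
Product: 17 4-[(1S)-1-[2,4-bis(benzyloxy)-6-hydroxy-3-methylphenyl]-3-methylbutyl]-5-hydroxy-2,2,6,6-tetramethylcyclohex-4-ene-1,3-dione, via acyclic diketo ester 16 (not isolated)
Conditions: 15 (2.2 equiv), LDA (2.4 equiv), THF, −78 °C; add 12; −78 °C to rt; 1 M HCl at 0 °C
Reagents that add atoms: none
Why: Crossed Claisen acylation of the lithium enolate of 15 by the aryl lactone (aryloxide leaving group; the excess enolate also covers acylation through the ketene if the lactone is enolised first) followed by Dieckmann closure of the methylene ketone onto the methyl ester should build the six-membered triketone and free the phenol, while the stereocentre, β to the reacting carbonyl, is untouched and changes descriptor from R to S only through the priority rules.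

Step 9
Reactants: 17 4-[(1S)-1-[2,4-bis(benzyloxy)-6-hydroxy-3-methylphenyl]-3-methylbutyl]-5-hydroxy-2,2,6,6-tetramethylcyclohex-4-ene-1,3-dione
Product: 18 4-[(1S)-1-[2,4-bis(benzyloxy)-6-hydroxy-3-methylphenyl]-3-methylbutyl]-5-methoxy-2,2,6,6-tetramethylcyclohex-4-ene-1,3-dione
Conditions: TMSCHN2 (1.2 equiv), toluene/MeOH (4:1), 0 °C
Reagents that add atoms: (trimethylsilyl)diazomethane, C[Si](C)(C)C=[N+]=[N-]
Why: The triketone enol, a vinylogous carboxylic acid, should protonate the diazoalkane and be O-methylated far faster than the hindered phenol (diazoalkane esterification type), and as an enol ether the side chain can no longer fragment by retro-Michael loss of the triketone.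

Step 10
Reactants: 18 4-[(1S)-1-[2,4-bis(benzyloxy)-6-hydroxy-3-methylphenyl]-3-methylbutyl]-5-methoxy-2,2,6,6-tetramethylcyclohex-4-ene-1,3-dione; 7 paraformaldehyde
Product: 19 4,6-bis(benzyloxy)-2-hydroxy-3-[(1S)-1-(2-methoxy-3,3,5,5-tetramethyl-4,6-dioxocyclohex-1-en-1-yl)-3-methylbutyl]-5-methylbenzaldehyde
Conditions: MgCl2 (anhydrous, 3 equiv), Et3N (6 equiv), 7 (8 equiv), THF, 65 °C; 1 M HCl work-up
Reagents that add atoms: none
Why: Magnesium-mediated ortho-formylation should deliver the aldehyde to the only unsubstituted ring carbon, ortho to the free hydroxyl, and the mild amine base and moderate temperature leave the hindered enol ether and the stereocentre alone.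

Step 11
Reactants: 19 4,6-bis(benzyloxy)-2-hydroxy-3-[(1S)-1-(2-methoxy-3,3,5,5-tetramethyl-4,6-dioxocyclohex-1-en-1-yl)-3-methylbutyl]-5-methylbenzaldehyde; 20 styrene; 21 trimethyl orthoformate
Product: 24 4-[(1S)-1-[(2R)-5,7-bis(benzyloxy)-4-methoxy-6-methyl-2-phenyl-3,4-dihydro-2H-chromen-8-yl]-3-methylbutyl]-5-methoxy-2,2,6,6-tetramethylcyclohex-4-ene-1,3-dione (both C4 epimers), via dimethyl acetal 22 (not isolated), via methoxy ortho-quinone methide 23 (not isolated)
Conditions: 21 (1.5 equiv), 20 (5 equiv), BINOL-derived N-triflyl imidodiphosphorimidate Brønsted acid with 3,3'-aryl groups (enantiomer giving 2R, 5 mol%), 5 Å molecular sieves, CHCl3, −30 °C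
Reagents that add atoms: none
Why: Proposed new method: the orthoformate converts the hindered aldehyde into its dimethyl acetal, which the strong confined acid ionises with loss of methanol to a methoxy-substituted ortho-quinone methide (a benzylic oxocarbenium) held as a contact ion pair with the chiral anion, after which the CH2 terminus of styrene bonds to C4 and the benzylic cation developing at C2 is captured by the C8a oxygen in an asynchronous inverse-electron-demand oxa-[4+2] cycloaddition. The closest known chemistry is the achiral acid-catalysed three-component condensation of salicylaldehydes, trimethyl orthoformate and styrenes to 4-methoxy-2-arylchromans together with confined imidodiphosphorimidate catalysis of cycloadditions of ortho-quinone methides and oxocarbenium ions with simple olefins; their combination on a fully substituted ring is untested. Ring C closes as a six-membered [4+2] cycloadduct, four atoms (O1, C8a, C4a, C4) coming from the heterodiene and C2–C3 from styrene, with O1–C2 formed last by cation capture. C2 is set by the chiral anion, which shields one face of the ion pair so that styrene approaches to give 2R (catalyst control, the remote side-chain centre acting only as a matched or mismatched bias), and C4 forms as a mixture that step 12 erases. The 2-phenyl regiochemistry follows from Markovnikov attack that places the charge on the benzylic carbon, the ring fusion is unambiguous because C8a carries the only free hydroxyl, and the electron-rich ring stabilises the cationic diene against side reactions. The enol is carried as its methyl ether because that group is degenerate under methanol/orthoformate exchange and a free enol would be methylated in the flask anyway.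

Step 12
Reactants: 24 4-[(1S)-1-[(2R)-5,7-bis(benzyloxy)-4-methoxy-6-methyl-2-phenyl-3,4-dihydro-2H-chromen-8-yl]-3-methylbutyl]-5-methoxy-2,2,6,6-tetramethylcyclohex-4-ene-1,3-dione
Product: 25 (2R)-5,7-bis(benzyloxy)-8-[(1S)-1-(2-methoxy-3,3,5,5-tetramethyl-4,6-dioxocyclohex-1-en-1-yl)-3-methylbutyl]-6-methyl-2-phenyl-2,3-dihydro-4H-chromen-4-one
Conditions: DDQ (1.5 equiv), CH2Cl2/H2O (10:1), 0 °C to rt
Reagents that add atoms: water, O
Why: DDQ should abstract hydride from the C4–H activated by its methoxy group and by the 5,7-dialkoxy ring (the oxidative cleavage that removes p-methoxybenzyl ethers), water adds to the oxocarbenium and the hemiketal loses methanol to give the aryl ketone from either C4 epimer, while the side-chain methine, flanked by two ortho substituents, cannot align with the ring π system and C2 is left alone.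

Step 13
Reactants: 25 (2R)-5,7-bis(benzyloxy)-8-[(1S)-1-(2-methoxy-3,3,5,5-tetramethyl-4,6-dioxocyclohex-1-en-1-yl)-3-methylbutyl]-6-methyl-2-phenyl-2,3-dihydro-4H-chromen-4-one
Product: 26 (2R)-5,7-bis(benzyloxy)-8-[(1S)-1-(2-hydroxy-3,3,5,5-tetramethyl-4,6-dioxocyclohex-1-en-1-yl)-3-methylbutyl]-6-methyl-2-phenyl-2,3-dihydro-4H-chromen-4-one
Conditions: 2 M HCl (aq)/THF (1:3), 45 °C
Reagents that add atoms: water, O
Why: Acid-catalysed hydrolysis of the vinylogous methyl ester (water adds to the protonated β-methoxy enone, methanol leaves) should free the enol while O7 is still benzylated, so cyclodehydration onto the triketone is impossible and no base is present to open the flavanone at C2.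

Step 14
Reactants: 26 (2R)-5,7-bis(benzyloxy)-8-[(1S)-1-(2-hydroxy-3,3,5,5-tetramethyl-4,6-dioxocyclohex-1-en-1-yl)-3-methylbutyl]-6-methyl-2-phenyl-2,3-dihydro-4H-chromen-4-one
Product: 27 (2R)-5,7-dihydroxy-8-[(1S)-1-(2-hydroxy-3,3,5,5-tetramethyl-4,6-dioxocyclohex-1-en-1-yl)-3-methylbutyl]-6-methyl-2-phenyl-2,3-dihydro-4H-chromen-4-one (CNP0249552.1)
Conditions: H2 (1 atm), Pd/C (10 wt%), EtOAc, rt
Reagents that add atoms: none
Why: Hydrogenolysis of the two aryl benzyl ethers over palladium on carbon at atmospheric pressure should leave the aryl ketone, the cyclic benzylic ether at C2 and the tetrasubstituted enol untouched, so both stereocentres pass unchanged into the target.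

Compound list
1 | 3,5-dihydroxy-4-methylbenzoic acid | Cc1c(O)cc(C(=O)O)cc1O | starting material
2 | benzyl 3,5-bis(benzyloxy)-4-methylbenzoate | Cc1c(OCc2ccccc2)cc(C(=O)OCc2ccccc2)cc1OCc1ccccc1 | intermediate
3 | 3,5-bis(benzyloxy)-4-methylbenzoic acid | Cc1c(OCc2ccccc2)cc(C(=O)O)cc1OCc1ccccc1 | intermediate
4 | 1-[3,5-bis(benzyloxy)-4-methylphenyl]ethan-1-one | CC(=O)c1cc(OCc2ccccc2)c(C)c(OCc2ccccc2)c1 | intermediate
5 | 3,5-bis(benzyloxy)-4-methylphenyl acetate | CC(=O)Oc1cc(OCc2ccccc2)c(C)c(OCc2ccccc2)c1 | intermediate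
6 | 3,5-bis(benzyloxy)-4-methylphenol | Cc1c(OCc2ccccc2)cc(O)cc1OCc1ccccc1 | intermediate
7 | paraformaldehyde (formaldehyde unit) | C=O | starting material
8 | 4,6-bis(benzyloxy)-2-hydroxy-5-methylbenzaldehyde | Cc1c(OCc2ccccc2)cc(O)c(C=O)c1OCc1ccccc1 | intermediate
9 | ethyl (triphenylphosphoranylidene)acetate | CCOC(=O)C=P(c1ccccc1)(c1ccccc1)c1ccccc1 | starting material
10 | 5,7-bis(benzyloxy)-6-methyl-2H-chromen-2-one | Cc1c(OCc2ccccc2)cc2OC(=O)C=Cc2c1OCc1ccccc1 | intermediate
11 | isobutylmagnesium bromide | CC(C)C[Mg]Br | starting material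
12 | (4R)-5,7-bis(benzyloxy)-6-methyl-4-(2-methylpropyl)-3,4-dihydro-2H-chromen-2-one | Cc1c(OCc2ccccc2)cc2OC(=O)C[C@@H](CC(C)C)c2c1OCc1ccccc1 | intermediate
13 | methyl isobutyrate | COC(=O)C(C)C | starting material
14 | isobutyryl chloride | CC(C)C(=O)Cl | starting material
15 | methyl 2,2,4-trimethyl-3-oxopentanoate | COC(=O)C(C)(C)C(=O)C(C)C | intermediate
16 | methyl (7R)-7-[2,4-bis(benzyloxy)-6-hydroxy-3-methylphenyl]-2,2,4,4,9-pentamethyl-3,5-dioxodecanoate | COC(=O)C(C)(C)C(=O)C(C)(C)C(=O)C[C@@H](CC(C)C)c1c(O)cc(OCc2ccccc2)c(C)c1OCc1ccccc1 | intermediate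
17 | 4-[(1S)-1-[2,4-bis(benzyloxy)-6-hydroxy-3-methylphenyl]-3-methylbutyl]-5-hydroxy-2,2,6,6-tetramethylcyclohex-4-ene-1,3-dione | Cc1c(OCc2ccccc2)cc(O)c([C@H](CC(C)C)C2=C(O)C(C)(C)C(=O)C(C)(C)C2=O)c1OCc1ccccc1 | intermediate
18 | 4-[(1S)-1-[2,4-bis(benzyloxy)-6-hydroxy-3-methylphenyl]-3-methylbutyl]-5-methoxy-2,2,6,6-tetramethylcyclohex-4-ene-1,3-dione | Cc1c(OCc2ccccc2)cc(O)c([C@H](CC(C)C)C2=C(OC)C(C)(C)C(=O)C(C)(C)C2=O)c1OCc1ccccc1 | intermediate
19 | 4,6-bis(benzyloxy)-2-hydroxy-3-[(1S)-1-(2-methoxy-3,3,5,5-tetramethyl-4,6-dioxocyclohex-1-en-1-yl)-3-methylbutyl]-5-methylbenzaldehyde | Cc1c(OCc2ccccc2)c(C=O)c(O)c([C@H](CC(C)C)C2=C(OC)C(C)(C)C(=O)C(C)(C)C2=O)c1OCc1ccccc1 | intermediate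
20 | styrene | C=Cc1ccccc1 | starting material
21 | trimethyl orthoformate | COC(OC)OC | starting material
22 | dimethyl acetal of 19 | Cc1c(OCc2ccccc2)c(C(OC)OC)c(O)c([C@H](CC(C)C)C2=C(OC)C(C)(C)C(=O)C(C)(C)C2=O)c1OCc1ccccc1 | intermediate
23 | methoxy ortho-quinone methide from 22 (neutral form of the ion pair) | CC1=C(OCc2ccccc2)C(=COC)C(=O)C([C@H](CC(C)C)C2=C(OC)C(C)(C)C(=O)C(C)(C)C2=O)=C1OCc1ccccc1 | intermediate
24 | 4-[(1S)-1-[(2R)-5,7-bis(benzyloxy)-4-methoxy-6-methyl-2-phenyl-3,4-dihydro-2H-chromen-8-yl]-3-methylbutyl]-5-methoxy-2,2,6,6-tetramethylcyclohex-4-ene-1,3-dione (C4 epimers) | Cc1c(OCc3ccccc3)c2c(c([C@H](CC(C)C)C3=C(OC)C(C)(C)C(=O)C(C)(C)C3=O)c1OCc1ccccc1)O[C@@H](c1ccccc1)CC2OC | intermediate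
25 | (2R)-5,7-bis(benzyloxy)-8-[(1S)-1-(2-methoxy-3,3,5,5-tetramethyl-4,6-dioxocyclohex-1-en-1-yl)-3-methylbutyl]-6-methyl-2-phenyl-2,3-dihydro-4H-chromen-4-one | Cc1c(OCc3ccccc3)c2c(c([C@H](CC(C)C)C3=C(OC)C(C)(C)C(=O)C(C)(C)C3=O)c1OCc1ccccc1)O[C@@H](c1ccccc1)CC2=O | intermediate
26 | (2R)-5,7-bis(benzyloxy)-8-[(1S)-1-(2-hydroxy-3,3,5,5-tetramethyl-4,6-dioxocyclohex-1-en-1-yl)-3-methylbutyl]-6-methyl-2-phenyl-2,3-dihydro-4H-chromen-4-one | Cc1c(OCc3ccccc3)c2c(c([C@H](CC(C)C)C3=C(O)C(C)(C)C(=O)C(C)(C)C3=O)c1OCc1ccccc1)O[C@@H](c1ccccc1)CC2=O | intermediate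
27 | (2R)-5,7-dihydroxy-8-[(1S)-1-(2-hydroxy-3,3,5,5-tetramethyl-4,6-dioxocyclohex-1-en-1-yl)-3-methylbutyl]-6-methyl-2-phenyl-2,3-dihydro-4H-chromen-4-one | Cc1c(O)c2c(c([C@H](CC(C)C)C3=C(O)C(C)(C)C(=O)C(C)(C)C3=O)c1O)O[C@@H](c1ccccc1)CC2=O | target

Total step count: 14. Longest linear sequence: 13 steps (steps 1 to 6 and 8 to 14).

Steps most likely to fail

Step 11. Facial control at C2 may be lost in the ion pair (background or mismatched pathway), or the C8a hydroxyl may be diverted into attack on the neighbouring enol ether carbon before styrene adds. Fallback with known chemistry: starting from 19, 20 and 21, the condensation is run with an achiral acid, Sc(OTf)3 in CH2Cl2, which is the established racemic three-component chroman synthesis. C2 then forms without control and the product is 24 together with its (2S)-epimer of the 4-methoxyflavan F1, each as a C4 epimer pair. Because the side-chain centre is already fixed, the C2 epimers are diastereomers and not enantiomers. The mixture is oxidised with DDQ and water as in step 12 to 25 and the (2S)-flavanone F2, which differ only at C2 and should be separable by chromatography or crystallisation. The route is rejoined at 25.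

Step 8. Proton transfer from the lactone to the hindered tetrasubstituted enolate may outrun C-acylation, so that enolisation and ketene-derived oligomerisation replace the Claisen adduct. The fallback sets out from 12 and moves the acylation to an acid chloride with the phenol masked. The lactone is opened with aqueous NaOH and both oxygens are silylated (TBSCl, imidazole, DMF) to the silyl ester silyl ether F3. Oxalyl chloride with catalytic DMF converts the silyl ester directly into the acid chloride F4. This acylates the lithium enolate of 15 at carbon (LDA, THF, −78 °C), as acetyl chloride does in the established synthesis of syncarpic acid, to give the silyl-protected diketo ester F5. LDA then effects the Dieckmann closure to the silyl-protected triketone F6, and buffered TBAF frees the phenol, returning to 17.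

Step 6. Conjugate addition at C4 may be slowed by the peri benzyloxy group and the electron-rich ring, allowing 1,2-addition to the lactone or erosion of enantioselectivity. The fallback sets out from 6 and delivers hydride instead of the alkyl group. Pechmann condensation of 6 with ethyl 5-methyl-3-oxohexanoate (Sc(OTf)3 cat., toluene, 80 °C) gives the 4-isobutylcoumarin F7. Copper hydride-catalysed asymmetric conjugate reduction (Cu(OAc)2, DTBM-SEGPHOS enantiomer chosen for 4R, diethoxymethylsilane, tBuOH, toluene) then sets the same centre and returns lactone 12.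

Further compounds
F1 | step 11 | 4-[(1S)-1-[(2S)-5,7-bis(benzyloxy)-4-methoxy-6-methyl-2-phenyl-3,4-dihydro-2H-chromen-8-yl]-3-methylbutyl]-5-methoxy-2,2,6,6-tetramethylcyclohex-4-ene-1,3-dione (C4 epimers) | Cc1c(OCc3ccccc3)c2c(c([C@H](CC(C)C)C3=C(OC)C(C)(C)C(=O)C(C)(C)C3=O)c1OCc1ccccc1)O[C@H](c1ccccc1)CC2OC
F2 | step 11 | (2S)-5,7-bis(benzyloxy)-8-[(1S)-1-(2-methoxy-3,3,5,5-tetramethyl-4,6-dioxocyclohex-1-en-1-yl)-3-methylbutyl]-6-methyl-2-phenyl-2,3-dihydro-4H-chromen-4-one | Cc1c(OCc3ccccc3)c2c(c([C@H](CC(C)C)C3=C(OC)C(C)(C)C(=O)C(C)(C)C3=O)c1OCc1ccccc1)O[C@H](c1ccccc1)CC2=O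
F3 | step 8 | tert-butyldimethylsilyl (3R)-3-[2,4-bis(benzyloxy)-6-(tert-butyldimethylsilyloxy)-3-methylphenyl]-5-methylhexanoate | Cc1c(OCc2ccccc2)cc(O[Si](C)(C)C(C)(C)C)c([C@H](CC(C)C)CC(=O)O[Si](C)(C)C(C)(C)C)c1OCc1ccccc1
F4 | step 8 | (3R)-3-[2,4-bis(benzyloxy)-6-(tert-butyldimethylsilyloxy)-3-methylphenyl]-5-methylhexanoyl chloride | Cc1c(OCc2ccccc2)cc(O[Si](C)(C)C(C)(C)C)c([C@H](CC(C)C)CC(=O)Cl)c1OCc1ccccc1
F5 | step 8 | methyl (7R)-7-[2,4-bis(benzyloxy)-6-(tert-butyldimethylsilyloxy)-3-methylphenyl]-2,2,4,4,9-pentamethyl-3,5-dioxodecanoate | Cc1c(OCc2ccccc2)cc(O[Si](C)(C)C(C)(C)C)c([C@H](CC(C)C)CC(=O)C(C)(C)C(=O)C(C)(C)C(=O)OC)c1OCc1ccccc1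
F6 | step 8 | 4-[(1S)-1-[2,4-bis(benzyloxy)-6-(tert-butyldimethylsilyloxy)-3-methylphenyl]-3-methylbutyl]-5-hydroxy-2,2,6,6-tetramethylcyclohex-4-ene-1,3-dione | Cc1c(OCc2ccccc2)cc(O[Si](C)(C)C(C)(C)C)c([C@H](CC(C)C)C2=C(O)C(C)(C)C(=O)C(C)(C)C2=O)c1OCc1ccccc1
F7 | step 6 | 5,7-bis(benzyloxy)-6-methyl-4-(2-methylpropyl)-2H-chromen-2-one | Cc1c(OCc2ccccc2)cc2OC(=O)C=C(CC(C)C)c2c1OCc1ccccc1
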